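**Assumptions:** The structure is taken exactly as drawn (C26H34Br2O4). Compounds 1, 2, 10 and 12 are taken to be commercial.

**Atom labels used below:** C1 = ArCH2. The ring is C2(=C3–Me)–C4–C5–C6(Br)–C7(Me). The chain is C8H2, C9/C10(Me) (epoxide), C11, C12, C13(Br), C14(Me2)–O. With these labels the target is 6S,7S,9S,10S,13R.

## Retrosynthetic overview
1. The epoxide is the last ring formed. It comes from the E-C9=C10 alkene of the 15-membered lactone by face-selective syn-dihydroxylation and a stereoretentive diol-to-epoxide closure, which also frees the phenol.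
2. The macrolactone is the second ring. C14–O and C13–Br form together in an anodic, bromide-mediated bromo-macrolactonisation of a seco-acid. This is the key step and it is new.
3. The seco-acid comes from two chemoselective Negishi couplings on one ring block: C10–C11 at an (E)-vinyl iodide, then C1–C2 at an enol triflate.
4. The ring block is the first ring and is bought as (R)-carvone. C7 is set by double α′-alkylation anti to the isopropenyl group. C6–Br comes from the isopropenyl group by Criegee rearrangement (retention) and then Appel bromination (inversion).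

## Route

**Step 1**
Reactants: 1 (R)-(–)-carvone; 2 1-bromobut-2-yne
Product: 3 (5R)-6-(but-2-yn-1-yl)carvone, a mixture of C6 epimers
Conditions: LDA, THF, –78 °C; then 2, –78 → –20 °C
Reagents that add atoms: none (2 is the alkylating partner)
Why: This is a kinetic cross-conjugated (α′) enolate alkylation with a reactive propargylic bromide, and the new C–H centre is erased in step 2, so its ratio does not matter.

**Step 2**
Reactants: 3
Product: 4 (5S,6R)-6-(but-2-yn-1-yl)-2,6-dimethyl-5-(prop-1-en-2-yl)cyclohex-2-en-1-one (6-Me trans, side chain cis to the isopropenyl group)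
Conditions: LDA, THF–DMPU, –78 °C; MeI, –78 → 0 °C
Reagents that add atoms: iodomethane, CI
Why: In this second α′-enolate alkylation MeI attacks the enolate face anti to the adjacent pseudo-axial isopropenyl group, which sets quaternary C7 by 1,2-induction from the purchased stereocentre.

**Step 3**
Reactants: 4
Product: 5 (5S,6R)-6-(but-2-yn-1-yl)-2,6-dimethyl-5-(prop-1-en-2-yl)cyclohex-1-en-1-yl triflate
Conditions: L-Selectride, THF, –78 °C; then Comins' reagent, –78 → 0 °C
Reagents that add atoms: Comins' reagent, FC(F)(F)S(=O)(=O)N(c1ccc(Cl)cn1)S(=O)(=O)C(F)(F)F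
Why: Conjugate reduction followed by enolate O-triflation locks the tetrasubstituted C2=C3 position regiospecifically, removes the carbonyl before a leaving group sits at C6, and touches no stereocentre.

**Step 4**
Reactants: 5
Product: 6 (1R,2R)-2-(but-2-yn-1-yl)-2,4-dimethyl-3-(triflyloxy)cyclohex-3-en-1-yl acetate
Conditions: O3, CH2Cl2–MeOH, NaHCO3, –78 °C (Sudan III end point); concentrate; Ac2O, Et3N, DMAP, CH2Cl2, 0 → 40 °C
Reagents that add atoms: ozone, [O-][O+]=O (ring-bound O); methanol, CO (acetate C=O oxygen). The acetyl carbons are the former isopropenyl carbons.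
Why: Only the electron-rich 1,1-disubstituted alkene is ozonised (the enol triflate and alkyne react much more slowly), and the acetylated α-methoxy hydroperoxide undergoes Criegee rearrangement with C6 migrating with retention.

**Step 5**
Reactants: 6
Product: 7 (5R,6R)-6-(but-2-yn-1-yl)-5-hydroxy-2,6-dimethylcyclohex-1-en-1-yl triflate (OH cis to the side chain, trans to 6-Me)
Conditions: DIBAL-H (2.2 equiv), CH2Cl2, –78 °C
Reagents that add atoms: none
Why: Reductive acetate cleavage under non-basic conditions spares the vinyl triflate and alkyne and leaves the stereocentres unchanged.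

**Step 6**
Reactants: 7
Product: 8 (5S,6S)-5-bromo-6-(but-2-yn-1-yl)-2,6-dimethylcyclohex-1-en-1-yl triflate
Conditions: CBr4, PPh3, 2,6-lutidine, toluene, 23 → 70 °C
Reagents that add atoms: carbon tetrabromide, BrC(Br)(Br)Br
Why: Appel bromination displaces the axial alkoxyphosphonium by SN2 with inversion, giving equatorial Br at C6 (S), cis to C7-Me and trans to the chain, and the electron-poor enol triflate cannot take part in a homoallyl rearrangement.

**Step 7**
Reactants: 8
Product: 9 (5S,6S)-5-bromo-6-[(2E)-3-iodobut-2-en-1-yl]-2,6-dimethylcyclohex-1-en-1-yl triflate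
Conditions: Cp2Zr(H)Cl (2.2 equiv), THF, 23 → 40 °C; I2, 0 °C
Reagents that add atoms: iodine, II
Why: Syn-hydrozirconation under equilibrating conditions (excess reagent) puts Zr next to the methyl group, away from the neopentyl C8, and iodinolysis with retention gives the E-iodide.

**Step 8**
Reactants: 9; 10 5-bromo-2-methylpent-2-ene
Product: 11 (5S,6S)-5-bromo-6-[(2E)-3,7-dimethylocta-2,6-dien-1-yl]-2,6-dimethylcyclohex-1-en-1-yl triflate
Conditions: 10, Mg then ZnBr2, THF; add 9, PdCl2(dppf) (3 mol %), THF, 23 °C
Reagents that add atoms: none (10 enters as its organozinc)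
Why: This sp2–sp3 Negishi coupling retains the alkene geometry, the unhindered vinyl iodide reacts well before the hindered triflate, and the unactivated secondary bromide is inert to Pd(dppf).

**Step 9**
Reactants: 12 4-hydroxy-3-methylbenzoic acid
Product: 13 4-acetoxy-3-methylbenzoic acid
Conditions: Ac2O, pyridine, 23 °C; aqueous work-up
Reagents that add atoms: acetic anhydride, CC(=O)OC(C)=O
Why: Phenol acetylation makes the oxygen non-nucleophilic and deactivates the ring towards Br+ in steps 10 and 13.

**Step 10**
Reactants: 13
Product: 14 4-acetoxy-3-(bromomethyl)benzoic acid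
Conditions: NBS, blue LED, PhCF3, 40 °C
Reagents that add atoms: N-bromosuccinimide, O=C1CCC(=O)N1Br
Why: This is a Wohl–Ziegler benzylic bromination at the only benzylic C–H site.

**Step 11**
Reactants: 14
Product: 15 tert-butyldimethylsilyl 4-acetoxy-3-(bromomethyl)benzoate
Conditions: TBSCl, i-Pr2NEt, CH2Cl2, 0 °C
Reagents that add atoms: TBSCl, CC(C)(C)[Si](C)(C)Cl
Why: The silyl ester removes the acidic proton so that a benzylic zinc reagent can form, and it falls off on mild aqueous acid work-up.

**Step 12**
Reactants: 11; 15
Product: 16 4-acetoxy-3-{[(5S,6S)-5-bromo-6-geranyl-2,6-dimethylcyclohex-1-en-1-yl]methyl}benzoic acid (seco-acid)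
Conditions: 15, Zn dust, LiCl, THF, 0 °C; add 11, Pd(OAc)2 / SPhos (5/10 mol %), 50 °C; then AcOH–THF–H2O, 23 °C
Reagents that add atoms: none
Why: Negishi coupling of a benzylic zinc with a 2,6,6-trisubstituted cyclohexenyl triflate gives the tetrasubstituted alkene with no positional ambiguity; the aryl acetate and secondary bromide tolerate RZnX, and the silyl ester hydrolyses on work-up.

**Step 13 (key step)**
Reactants: 16
Product: 17 (13R)-bromo 15-membered macrolactone with the phenol as acetate and the E-C9=C10 and C2=C3 alkenes intact
Conditions: undivided cell, RVC anode, Pt cathode; 2,4,6-collidine·HBr (1.1 equiv), 2,4,6-collidine (3 equiv), n-Bu4NPF6 (0.1 M), CH2Cl2–MeCN 4:1, 1 mM, –20 °C, dark, about 1 mA cm⁻², 2.2 F mol⁻¹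
Reagents that add atoms: 2,4,6-collidinium bromide, Cc1cc(C)[nH+]c(C)c1.[Br-]
Why: Proposed new method: one equivalent of bromide is oxidised at about +0.8 V, below the alkene, arene and collidine potentials, and is released by the current as collidine-ligated Br+, so free Br⁻/Br2 and hence dibromide formation stay minimal, while the cathode reduces the collidinium and carboxylic acid protons to H2 and supplies the carboxylate; Br+ exchanges reversibly among the three alkenes and only the terminal C13=C14 bromiranium can be opened irreversibly at its tertiary carbon by the tethered carboxylate through an unstrained anti-periplanar 15-membered transition state, helped by zwitterion attraction in a low-polarity medium that disfavours cation–olefin cyclisation; under these Curtin–Hammett conditions the rigid aryl–CH2–cyclohexene hinge (C6/C7 from carvone) and the E-alkene are predicted to allow closure only from the C13-Re bromiranium, giving 13R, though that sense has not been modelled; the closest known reactions are bromide-mediated anodic bromolactonisation to 5- and 6-membered lactones and stoichiometric bis(collidine)halonium macro-halolactonisation of ω-alkenoic acids.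

**Step 14**
Reactants: 17
Product: 18 (9S,10S)-diol of 17
Conditions: OsO4 (5 mol %), NMO, MeSO2NH2, acetone–H2O, 0 → 23 °C
Reagents that add atoms: osmium tetroxide, O=[Os](=O)(=O)=O; NMO (terminal O source), C[N+]1([O-])CCOCC1
Why: In this Upjohn syn-dihydroxylation the hindered tetrasubstituted C2=C3 alkene is inert, and peripheral attack on the E-alkene, whose inner face is blocked by the macrocycle, is expected to fall on the Si,Si face under control of C6/C7/C13 and so set C9 and C10; the sense of this facial bias is a prediction that has not been modelled.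

**Step 15**
Reactants: 18
Product: 19 target
Conditions: MeC(OMe)3, PPTS (cat.), CH2Cl2; evaporate; AcBr, CH2Cl2, 0 °C; evaporate; K2CO3, MeOH, 0 → 23 °C
Reagents that add atoms: none (all orthoacetate- and AcBr-derived atoms leave again)
Why: The Kolb–Sharpless one-pot diol-to-epoxide sequence (acetoxonium opening by Br⁻, then closure) inverts the same carbon twice, so the syn-diol of the E-alkene gives the trans (9S,10S)-epoxide; the same methanolysis removes the aryl acetate, and the hindered tertiary benzoate and both secondary bromides survive.

## Compound list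
| No. | Name | SMILES | Role |
|---|---|---|---|
| 1 | (R)-(–)-carvone | `CC1=CC[C@H](CC1=O)C(C)=C` | starting material |
| 2 | 1-bromobut-2-yne | `CC#CCBr` | starting material |
| 3 | (5R)-6-(but-2-ynyl)carvone (C6 epimers) | `CC1=CC[C@@H](C(C)=C)C(CC#CC)C1=O` | intermediate |
| 4 | (5S,6R)-6-(but-2-ynyl)-6-methylcarvone | `CC1=CC[C@@H](C(C)=C)[C@@](C)(CC#CC)C1=O` | intermediate |
| 5 | enol triflate | `CC1=C(OS(=O)(=O)C(F)(F)F)[C@](C)(CC#CC)[C@H](C(C)=C)CC1` | intermediate |
| 6 | C6 acetate | `CC1=C(OS(=O)(=O)C(F)(F)F)[C@](C)(CC#CC)[C@H](OC(C)=O)CC1` | intermediate |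
| 7 | C6 alcohol | `CC1=C(OS(=O)(=O)C(F)(F)F)[C@](C)(CC#CC)[C@H](O)CC1` | intermediate |
| 8 | C6 bromide | `CC1=C(OS(=O)(=O)C(F)(F)F)[C@](C)(CC#CC)[C@@H](Br)CC1` | intermediate |
| 9 | (E)-vinyl iodide | `CC1=C(OS(=O)(=O)C(F)(F)F)[C@](C)(C/C=C(/I)C)[C@@H](Br)CC1` | intermediate |
| 10 | 5-bromo-2-methylpent-2-ene | `CC(C)=CCCBr` | starting material |
| 11 | geranyl bromo-triflate | `CC1=C(OS(=O)(=O)C(F)(F)F)[C@](C)(C/C=C(\C)CCC=C(C)C)[C@@H](Br)CC1` | intermediate |
| 12 | 4-hydroxy-3-methylbenzoic acid | `Cc1cc(ccc1O)C(=O)O` | starting material |
| 13 | 4-acetoxy-3-methylbenzoic acid | `CC(=O)Oc1ccc(cc1C)C(=O)O` | intermediate |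
| 14 | 4-acetoxy-3-(bromomethyl)benzoic acid | `CC(=O)Oc1ccc(cc1CBr)C(=O)O` | intermediate |
| 15 | TBS 4-acetoxy-3-(bromomethyl)benzoate | `CC(=O)Oc1ccc(cc1CBr)C(=O)O[Si](C)(C)C(C)(C)C` | intermediate |
| 16 | seco-acid | `CC1=C(Cc2cc(ccc2OC(C)=O)C(=O)O)[C@](C)(C/C=C(\C)CCC=C(C)C)[C@@H](Br)CC1` | intermediate |
| 17 | bromo-macrolactone (aryl acetate) | `CC1=C2Cc3cc(ccc3OC(C)=O)C(=O)OC(C)(C)[C@H](Br)CC/C(C)=C/C[C@]2(C)[C@@H](Br)CC1` | intermediate |
| 18 | (9S,10S)-diol | `CC1=C2Cc3cc(ccc3OC(C)=O)C(=O)OC(C)(C)[C@H](Br)CC[C@](C)(O)[C@@H](O)C[C@]2(C)[C@@H](Br)CC1` | intermediate |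
| 19 | CID46880797 | `CC1=C2Cc3cc(ccc3O)C(=O)OC(C)(C)[C@H](Br)CC[C@]3(C)O[C@H]3C[C@]2(C)[C@@H](Br)CC1` | target |

## Step count
- **Total steps:** 15.
- **Longest linear sequence:** 12 (steps 1–8, then 12–15).

## Steps most likely to fail

**1. Step 13 (new electrochemical bromo-macrolactonisation).**
- Risks: cation–olefin cyclisation of the C9=C10/C13=C14 1,5-diene, allylic bromide formation, and low or wrong diastereoselectivity at C13.
- Fallback (known chemistry): buy C13 instead of making it in the ring closure.
  - In step 8, couple 9 with the organozinc from (S)-4-(2-iodoethyl)-2,2,5,5-tetramethyl-1,3-dioxolane. This iodide comes from L-malic-acid-derived (S)-α-hydroxy-γ-butyrolactone by MeMgBr addition, acetonide formation and I2/PPh3.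
  - After step 12, remove the acetonide and close a 14-membered lactone on the secondary C13–OH (Shiina or Yamaguchi).
  - Ionise the tertiary C14–OH so that the 2-aryl-1,3-dioxolan-2-ylium ion is opened by bromide at C13 with a single inversion (13S-OH → 13R-Br). This gives the tertiary ester and the 15-membered ring stereospecifically.

**2. Step 6 (SN2 at a neopentyl-type secondary carbon).**
- Risks: elimination to the C5=C6 alkene, or rearrangement.
- Fallback: make the C–Br bond by a radical route. Ozonise 5 with reductive work-up to the C6 methyl ketone and oxidise it to the acid by the haloform reaction. Photolyse the derived Barton ester in BrCCl3 (Barton decarboxylative bromination); bromine transfer is expected on the face anti to the bulkier C7 side chain.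

**3. Step 14 (facial selectivity of the macrocyclic dihydroxylation).**
- Risk: the preferred face is not predictable with confidence.
- Fallback: set C9/C10 before the arene is attached, using a ring-fused iodolactonisation.
  - Convert triflate 11 to the C1 acid by Pd-catalysed hydroxycarbonylation.
  - Treat with I2/NaHCO3. In the fused half-chair transition state the C10 substituent sits pseudo-equatorial and H-9 is syn to C7-Me, which predicts 9S.
  - K2CO3/MeOH gives the (9S,10S)-epoxy ester, and DIBAL-H gives the allylic alcohol.
  - Attach the arene by Pd-catalysed allyl–aryl coupling. Carry the epoxide through the ring closure masked as its bromo-acetate, which the final K2CO3/MeOH step re-closes.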